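**Strategy.** All three bicyclic units are made from one building block, a 15‑silyloxy‑drim‑8(12)‑en‑11‑ol, which is then etherified with isocitrates from (R)‑malic acid and joined by esterification. The route rests on the quaternary C‑4 of ring A (C‑1 to C‑5, C‑10): its hydroxymethyl carbon C‑15 is treated as a ring carbon excised from a seven‑membered ring. An enantioselectively epoxidised 3‑methylcyclohept‑2‑enone undergoes a stereospecific Lewis‑acid 1,2‑acyl shift that contracts the ring to the cyclohexanone bearing C‑4 with CH3 and CHO in place; the ketone carbon becomes C‑5, and C‑5, C‑10 and C‑9 are then relayed from C‑4 in a cation–olefin closure of ring B.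

Key step: step 2

Remark on numbering: each bicyclic unit is numbered as a drimane (ring carbons C‑1 to C‑10, C‑11 on C‑9, C‑12 the exocyclic methylene carbon on C‑8); C‑15 is used here for the oxygen‑bearing carbon on C‑4 (α, equatorial). Isocitrates are named as propane‑1,2,3‑tricarboxylates with the oxygen on C‑1.
Assumption: 3‑methylcyclohept‑2‑en‑1‑one, (R)‑malic acid and all reagents named are purchased; the epoxidation catalyst is used as the pseudo‑enantiomer that delivers the (2R,3R)‑epoxide.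

Step 1
Reactants: 1 3‑methylcyclohept‑2‑en‑1‑one
Product: 2 (2R,3R)‑2,3‑epoxy‑3‑methylcycloheptan‑1‑one
Conditions: 9‑amino‑9‑deoxy‑epi‑cinchona primary amine·2 CF3CO2H (10 mol %), 50% aq H2O2, dioxane, 30 °C
Reagents that add atoms: hydrogen peroxide, OO
Why: Amine‑salt‑catalysed nucleophilic epoxidation of a cyclic enone through its iminium ion; the chiral amine selects the enone face and so sets both epoxide carbons (C‑3 is the future C‑4) together.

Step 2
Reactants: 2 (2R,3R)‑2,3‑epoxy‑3‑methylcycloheptan‑1‑one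
Product: 3 (S)‑1‑methyl‑2‑oxocyclohexane‑1‑carbaldehyde
Conditions: BF3·OEt2, CH2Cl2, −40 → 0 °C
Reagents that add atoms: none
Why: BF3 binds the epoxide oxygen, the C–O bond at the tertiary, methyl‑bearing C‑3 ionises and, as it breaks, the acyl carbon C‑1 shifts from C‑2 to C‑3, so that C‑2 leaves the ring as the formyl carbon (later C‑15) and keeps the oxygen. The closest known reaction type is the BF3‑mediated rearrangement of cyclic α,β‑epoxy ketones to ring‑contracted β‑keto aldehydes (semipinacol‑type 1,2‑acyl shift). No ring is closed by cyclisation: the seven‑membered carbocycle becomes, by a ring‑contracting 1,2‑shift, the six‑membered ring that serves as ring A (C‑4 = old C‑3, C‑5 = old C‑1, C‑10 and C‑1 to C‑3 = old C‑7 to C‑4). The new quaternary centre C‑4 is controlled by the epoxide configuration, because the acyl carbon enters anti to the departing oxygen with inversion at C‑3, so the (2R,3R)‑epoxide should give the (S)‑aldehyde. The step needs acyl migration to win over hydride migration (which would give the 1,2‑dione) and to stay concerted; the tertiary migration terminus, the high migratory aptitude of the acyl group and a cold, non‑coordinating solvent should secure this.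

Step 3
Reactants: 3 (S)‑1‑methyl‑2‑oxocyclohexane‑1‑carbaldehyde
Product: 4 (S)‑2‑(hydroxymethyl)‑2‑methylcyclohexan‑1‑one
Conditions: LiAlH(OtBu)3 (1.05 equiv), THF, −78 °C; cold aq NH4Cl
Reagents that add atoms: none
Why: Chemoselective hydride reduction; the bulky alkoxyaluminium hydride reduces the aldehyde at low temperature but not the hindered ketone, and has no hydroxyl‑directed pathway to the diol.

Step 4
Reactants: 4 (S)‑2‑(hydroxymethyl)‑2‑methylcyclohexan‑1‑one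
Product: 5 (S)‑2‑[(tert‑butyldiphenylsilyl)oxymethyl]‑2‑methylcyclohexan‑1‑one
Conditions: TBDPSCl, imidazole, DMF, rt
Reagents that add atoms: tert‑butyl(chloro)diphenylsilane, CC(C)(C)[Si](Cl)(c1ccccc1)c1ccccc1
Why: Imidazole‑promoted silylation of the primary alcohol gives a bulky ether that tolerates bases and Lewis acids.

Step 5
Reactants: 5 (S)‑2‑[(tert‑butyldiphenylsilyl)oxymethyl]‑2‑methylcyclohexan‑1‑one
Product: 6 (2S,6RS)‑2‑[(tert‑butyldiphenylsilyl)oxymethyl]‑2,6‑dimethylcyclohexan‑1‑one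
Conditions: LiN(iPr)2, THF, −78 °C; MeI, −78 → 0 °C
Reagents that add atoms: iodomethane, CI
Why: Enolate alkylation; only C‑6 (future C‑10) can be enolised because the other α‑carbon is quaternary, and the new centre is flattened again in step 6.

Step 6
Reactants: 6 (2S,6RS)‑2‑[(tert‑butyldiphenylsilyl)oxymethyl]‑2,6‑dimethylcyclohexan‑1‑one
Product: 7 (S)‑6‑[(tert‑butyldiphenylsilyl)oxymethyl]‑2,6‑dimethylcyclohex‑1‑en‑1‑yl trifluoromethanesulfonate
Conditions: KN(SiMe3)2, THF, −78 → 0 °C; PhNTf2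
Reagents that add atoms: N‑phenylbis(trifluoromethanesulfonimide), O=S(=O)(N(c1ccccc1)S(=O)(=O)C(F)(F)F)C(F)(F)F
Why: Enol triflate formation; the only remaining α‑hydrogen is removed and the tetrasubstituted potassium enolate is O‑sulfonylated.

Step 7
Reactants: 7 (S)‑6‑[(tert‑butyldiphenylsilyl)oxymethyl]‑2,6‑dimethylcyclohex‑1‑en‑1‑yl trifluoromethanesulfonate
Product: 8 ethyl 3‑{(R)‑6‑[(tert‑butyldiphenylsilyl)oxymethyl]‑2,6‑dimethylcyclohex‑1‑en‑1‑yl}propanoate
Conditions: BrZnCH2CH2CO2Et, PdCl2(dppf) (5 mol %), THF/DMA, 60 °C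
Reagents that add atoms: (3‑ethoxy‑3‑oxopropyl)zinc bromide, CCOC(=O)CC[Zn]Br
Why: Negishi cross‑coupling of an alkenyl triflate with a zinc homoenolate attaches C‑6 and C‑7 to C‑5.

Step 8
Reactants: 8 ethyl 3‑{(R)‑6‑[(tert‑butyldiphenylsilyl)oxymethyl]‑2,6‑dimethylcyclohex‑1‑en‑1‑yl}propanoate
Product: 9 methyl 5‑{(R)‑6‑[(tert‑butyldiphenylsilyl)oxymethyl]‑2,6‑dimethylcyclohex‑1‑en‑1‑yl}‑3‑oxopentanoate
Conditions: MeOAc, LiN(iPr)2 (3 equiv), THF, −78 °C; then 8, −78 → −20 °C; aq NH4Cl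
Reagents that add atoms: methyl acetate, COC(C)=O
Why: Crossed Claisen condensation; excess lithium enolate of methyl acetate acylates on the ethyl ester and deprotonates the β‑keto ester formed, which drives the reaction.

Step 9
Reactants: 9 methyl 5‑{(R)‑6‑[(tert‑butyldiphenylsilyl)oxymethyl]‑2,6‑dimethylcyclohex‑1‑en‑1‑yl}‑3‑oxopentanoate
Product: 10 methyl (4R,5R,9R,10S)‑15‑(tert‑butyldiphenylsilyloxy)‑8‑oxo‑12‑nordriman‑11‑oate
Conditions: SnCl4, CH2Cl2, −78 → 0 °C
Reagents that add atoms: none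
Why: Cation–olefin cyclisation; protonation of the tetrasubstituted alkene at C‑5 gives the tertiary C‑10 cation, which the enol carbon C‑9 of the β‑keto ester traps through a chair transition state to give the trans‑decalin (5α‑H, 10β‑CH3, equatorial C‑9 ester), and C‑4 should direct the face because the larger silyloxymethyl group takes the equatorial site and the methyl the axial site syn to the new angular methyl.

Step 10
Reactants: 10 methyl (4R,5R,9R,10S)‑15‑(tert‑butyldiphenylsilyloxy)‑8‑oxo‑12‑nordriman‑11‑oate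
Product: 11 methyl (4R,5R,9S,10S)‑15‑(tert‑butyldiphenylsilyloxy)drim‑8(12)‑en‑11‑oate
Conditions: Zn, CH2Br2, TiCl4, THF/CH2Cl2, 0 °C → rt
Reagents that add atoms: dibromomethane, BrCBr
Why: Lombardo methylenation converts easily enolised ketones, here a β‑keto ester, into the exocyclic alkene under non‑basic conditions that should not epimerise C‑9.

Step 11
Reactants: 11 methyl (4R,5R,9S,10S)‑15‑(tert‑butyldiphenylsilyloxy)drim‑8(12)‑en‑11‑oate
Product: 12 (4R,5R,9S,10S)‑15‑(tert‑butyldiphenylsilyloxy)drim‑8(12)‑en‑11‑ol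
Conditions: iBu2AlH, CH2Cl2, −78 → 0 °C
Reagents that add atoms: none
Why: Aluminium hydride reduction of the ester to the primary alcohol; silyl ether and alkene are inert.

Step 12
Reactants: 13 (R)‑malic acid
Product: 15 (R)‑malic acid 1‑methyl ester, via O‑trifluoroacetylmalic anhydride 14 (not isolated)
Conditions: (CF3CO)2O, 0 °C → rt; evaporate; MeOH, 0 °C → rt
Reagents that add atoms: methanol, CO
Why: Regioselective anhydride alcoholysis; methanol opens the cyclic anhydride at the carbonyl next to the acyloxy‑bearing carbon and also cleaves the trifluoroacetate.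

Step 13
Reactants: 15 (R)‑malic acid 1‑methyl ester
Product: 16 4‑tert‑butyl 1‑methyl (R)‑malate
Conditions: Cl3CC(=NH)OtBu, CH2Cl2/cyclohexane, rt
Reagents that add atoms: tert‑butyl 2,2,2‑trichloroacetimidate, CC(C)(C)OC(=N)C(Cl)(Cl)Cl
Why: Imidate esterification; the carboxylic acid is tert‑butylated without acid catalyst while the secondary alcohol is left.

Step 14
Reactants: 16 4‑tert‑butyl 1‑methyl (R)‑malate
Product: 17 3‑allyl 2‑tert‑butyl 1‑methyl (1R,2S)‑1‑hydroxypropane‑1,2,3‑tricarboxylate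
Conditions: LiN(SiMe3)2 (2.2 equiv), THF, −78 → −40 °C; BrCH2CO2CH2CH=CH2, −78 °C; AcOH quench at −78 °C
Reagents that add atoms: allyl bromoacetate, C=CCOC(=O)CBr
Why: Fráter–Seebach alkylation; the chelated alkoxide–enolate dianion is alkylated anti to the C‑2 oxygen of the malate, which sets the new centre and gives the natural (1R,2S) isocitrate configuration.

Step 15
Reactants: 15 (R)‑malic acid 1‑methyl ester
Product: 18 4‑allyl 1‑methyl (R)‑malate
Conditions: CH2=CHCH2Br, KHCO3, DMF, rt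
Reagents that add atoms: allyl bromide, C=CCBr
Why: Carboxylate O‑alkylation; bicarbonate does not deprotonate the alcohol.

Step 16
Reactants: 18 4‑allyl 1‑methyl (R)‑malate
Product: 19 2‑allyl 1,3‑dimethyl (1R,2S)‑1‑hydroxypropane‑1,2,3‑tricarboxylate
Conditions: LiN(SiMe3)2 (2.2 equiv), THF, −78 → −40 °C; BrCH2CO2Me, −78 °C; AcOH quench at −78 °C
Reagents that add atoms: methyl bromoacetate, COC(=O)CBr
Why: Fráter–Seebach alkylation as in step 14, with the same anti selectivity setting the (1R,2S) configuration.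

Step 17
Reactants: 12 (4R,5R,9S,10S)‑15‑(tert‑butyldiphenylsilyloxy)drim‑8(12)‑en‑11‑ol
Product: 20 (4R,5R,9S,10S)‑15‑(tert‑butyldiphenylsilyloxy)drim‑8(12)‑en‑11‑yl trifluoromethanesulfonate
Conditions: Tf2O, 2,6‑di‑tert‑butyl‑4‑methylpyridine, CH2Cl2, −78 → −20 °C; cold aq NaHCO3 wash, dried and kept as a cold CH2Cl2 solution for use the same day
Reagents that add atoms: trifluoromethanesulfonic anhydride, O=S(=O)(OS(=O)(=O)C(F)(F)F)C(F)(F)F
Why: O‑Sulfonylation of the primary alcohol in the presence of a hindered, non‑nucleophilic pyridine gives the β‑branched primary triflate, which should be stable enough in the cold to be divided between steps 18 and 19.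

Step 18
Reactants: 20 (4R,5R,9S,10S)‑15‑(tert‑butyldiphenylsilyloxy)drim‑8(12)‑en‑11‑yl trifluoromethanesulfonate; 17 3‑allyl 2‑tert‑butyl 1‑methyl (1R,2S)‑1‑hydroxypropane‑1,2,3‑tricarboxylate
Product: 21 3‑allyl 2‑tert‑butyl 1‑methyl (1R,2S)‑1‑{[(4R,5R,9S,10S)‑15‑(tert‑butyldiphenylsilyloxy)drim‑8(12)‑en‑11‑yl]oxy}propane‑1,2,3‑tricarboxylate
Conditions: 2,6‑di‑tert‑butyl‑4‑methylpyridine, CH2Cl2, −20 °C → rt → 40 °C
Reagents that add atoms: none
Why: Williamson‑type O‑alkylation of the hydroxy triester with a primary alkyl triflate under non‑basic conditions; the hindered pyridine only takes up the acid, so neither isocitrate centre is enolised and both are kept.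

Step 19
Reactants: 20 (4R,5R,9S,10S)‑15‑(tert‑butyldiphenylsilyloxy)drim‑8(12)‑en‑11‑yl trifluoromethanesulfonate; 19 2‑allyl 1,3‑dimethyl (1R,2S)‑1‑hydroxypropane‑1,2,3‑tricarboxylate
Product: 22 2‑allyl 1,3‑dimethyl (1R,2S)‑1‑{[(4R,5R,9S,10S)‑15‑(tert‑butyldiphenylsilyloxy)drim‑8(12)‑en‑11‑yl]oxy}propane‑1,2,3‑tricarboxylate
Conditions: 2,6‑di‑tert‑butyl‑4‑methylpyridine, CH2Cl2, −20 °C → rt → 40 °C
Reagents that add atoms: none
Why: Williamson‑type O‑alkylation with the alkyl triflate as in step 18, with retention at both isocitrate centres.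

Step 20
Reactants: 21 3‑allyl 2‑tert‑butyl 1‑methyl (1R,2S)‑1‑{[(4R,5R,9S,10S)‑15‑(tert‑butyldiphenylsilyloxy)drim‑8(12)‑en‑11‑yl]oxy}propane‑1,2,3‑tricarboxylate
Product: 23 3‑allyl 1‑methyl 2‑hydrogen (1R,2S)‑1‑{[(4R,5R,9S,10S)‑15‑(tert‑butyldiphenylsilyloxy)drim‑8(12)‑en‑11‑yl]oxy}propane‑1,2,3‑tricarboxylate
Conditions: ZnBr2 (5 equiv), CH2Cl2, rt
Reagents that add atoms: none
Why: Lewis‑acid cleavage of the tert‑butyl ester with loss of isobutene; allyl and methyl esters, silyl ether and alkene should survive.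

Step 21
Reactants: 22 2‑allyl 1,3‑dimethyl (1R,2S)‑1‑{[(4R,5R,9S,10S)‑15‑(tert‑butyldiphenylsilyloxy)drim‑8(12)‑en‑11‑yl]oxy}propane‑1,2,3‑tricarboxylate
Product: 24 2‑allyl 1,3‑dimethyl (1R,2S)‑1‑{[(4R,5R,9S,10S)‑15‑hydroxydrim‑8(12)‑en‑11‑yl]oxy}propane‑1,2,3‑tricarboxylate
Conditions: HF·pyridine, pyridine/THF, 0 °C → rt
Reagents that add atoms: none
Why: Fluoride‑mediated desilylation under buffered conditions that do not touch the esters.

Step 22
Reactants: 23 the C‑2 acid from step 20 (silyl ether at C‑15); 24 the C‑15 alcohol from step 21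
Product: 25 two‑unit ester (C‑2 carboxyl of 23 esterified by the C‑15 hydroxyl of 24; C‑15 silyl ether on the acid‑derived unit)
Conditions: 2‑methyl‑6‑nitrobenzoic anhydride, DMAP, Et3N, CH2Cl2, rt
Reagents that add atoms: none
Why: Shiina esterification; the mixed anhydride is attacked by the neopentyl‑type primary alcohol under DMAP catalysis at room temperature, which limits epimerisation next to the activated carboxyl.

Step 23
Reactants: 25 the silylated two‑unit ester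
Product: 26 two‑unit ester with free C‑15 hydroxyl
Conditions: HF·pyridine, pyridine/THF, 0 °C → rt
Reagents that add atoms: none
Why: Fluoride‑mediated desilylation as in step 21.

Step 24
Reactants: 23 the C‑2 acid from step 20 (silyl ether at C‑15); 26 the two‑unit alcohol
Product: 27 silylated three‑unit triallyl ester
Conditions: 2‑methyl‑6‑nitrobenzoic anhydride, DMAP, Et3N, CH2Cl2, rt
Reagents that add atoms: none
Why: Shiina esterification as in step 22 joins the third unit.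

Step 25
Reactants: 27 the silylated three‑unit triallyl ester
Product: 28 three‑unit triallyl ester with free C‑15 hydroxyl
Conditions: HF·pyridine, pyridine/THF, 0 °C → rt
Reagents that add atoms: none
Why: Fluoride‑mediated desilylation frees the terminal C‑15 hydroxyl.

Step 26
Reactants: 28 the three‑unit triallyl ester with free C‑15 hydroxyl
Product: 29 target
Conditions: Pd(PPh3)4 (10 mol %), morpholine, THF, rt
Reagents that add atoms: none
Why: Tsuji–Trost deallylation; zerovalent palladium ionises the three allyl esters to π‑allyl complexes that morpholine captures, which should free the three acids without touching methyl esters, alkenes or the alcohol.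

**Compound list**
1 | 3‑methylcyclohept‑2‑en‑1‑one | CC1=CC(=O)CCCC1 | starting material
2 | (2R,3R)‑2,3‑epoxy‑3‑methylcycloheptan‑1‑one | O=C1CCCC[C@@]2(C)O[C@@H]12 | intermediate
3 | (S)‑1‑methyl‑2‑oxocyclohexane‑1‑carbaldehyde | O=C[C@]1(C)CCCCC1=O | intermediate
4 | (S)‑2‑(hydroxymethyl)‑2‑methylcyclohexan‑1‑one | OC[C@]1(C)CCCCC1=O | intermediate
5 | (S)‑2‑[(tert‑butyldiphenylsilyl)oxymethyl]‑2‑methylcyclohexan‑1‑one | CC(C)(C)[Si](OC[C@]1(C)CCCCC1=O)(c1ccccc1)c1ccccc1 | intermediate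
6 | (2S,6RS)‑2‑[(tert‑butyldiphenylsilyl)oxymethyl]‑2,6‑dimethylcyclohexan‑1‑one | CC1CCC[C@@](C)(CO[Si](c2ccccc2)(c2ccccc2)C(C)(C)C)C1=O | intermediate
7 | (S)‑6‑[(tert‑butyldiphenylsilyl)oxymethyl]‑2,6‑dimethylcyclohex‑1‑en‑1‑yl trifluoromethanesulfonate | CC1=C(OS(=O)(=O)C(F)(F)F)[C@](C)(CO[Si](c2ccccc2)(c2ccccc2)C(C)(C)C)CCC1 | intermediate
8 | ethyl 3‑{(R)‑6‑[(tert‑butyldiphenylsilyl)oxymethyl]‑2,6‑dimethylcyclohex‑1‑en‑1‑yl}propanoate | CCOC(=O)CCC1=C(C)CCC[C@@]1(C)CO[Si](c1ccccc1)(c1ccccc1)C(C)(C)C | intermediate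
9 | methyl 5‑{(R)‑6‑[(tert‑butyldiphenylsilyl)oxymethyl]‑2,6‑dimethylcyclohex‑1‑en‑1‑yl}‑3‑oxopentanoate | COC(=O)CC(=O)CCC1=C(C)CCC[C@@]1(C)CO[Si](c1ccccc1)(c1ccccc1)C(C)(C)C | intermediate
10 | methyl (4R,5R,9R,10S)‑15‑(tert‑butyldiphenylsilyloxy)‑8‑oxo‑12‑nordriman‑11‑oate (trans‑decalin, 4β‑CH3, 5α‑H, 9β‑CO2Me, 10β‑CH3) | O=C1CC[C@H]2[C@](C)(CO[Si](c3ccccc3)(c3ccccc3)C(C)(C)C)CCC[C@]2(C)[C@H]1C(=O)OC | intermediate
11 | methyl (4R,5R,9S,10S)‑15‑(tert‑butyldiphenylsilyloxy)drim‑8(12)‑en‑11‑oate | C=C1CC[C@H]2[C@](C)(CO[Si](c3ccccc3)(c3ccccc3)C(C)(C)C)CCC[C@]2(C)[C@H]1C(=O)OC | intermediate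
12 | (4R,5R,9S,10S)‑15‑(tert‑butyldiphenylsilyloxy)drim‑8(12)‑en‑11‑ol | C=C1CC[C@H]2[C@](C)(CO[Si](c3ccccc3)(c3ccccc3)C(C)(C)C)CCC[C@]2(C)[C@H]1CO | intermediate
13 | (R)‑malic acid | O[C@H](CC(=O)O)C(=O)O | starting material
14 | (R)‑2‑(trifluoroacetoxy)succinic anhydride | O=C1C[C@@H](OC(=O)C(F)(F)F)C(=O)O1 | intermediate (not isolated)
15 | (R)‑malic acid 1‑methyl ester | COC(=O)[C@H](O)CC(=O)O | intermediate
16 | 4‑tert‑butyl 1‑methyl (R)‑malate | COC(=O)[C@H](O)CC(=O)OC(C)(C)C | intermediate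
17 | 3‑allyl 2‑tert‑butyl 1‑methyl (1R,2S)‑1‑hydroxypropane‑1,2,3‑tricarboxylate | COC(=O)[C@H](O)[C@H](CC(=O)OCC=C)C(=O)OC(C)(C)C | intermediate
18 | 4‑allyl 1‑methyl (R)‑malate | COC(=O)[C@H](O)CC(=O)OCC=C | intermediate
19 | 2‑allyl 1,3‑dimethyl (1R,2S)‑1‑hydroxypropane‑1,2,3‑tricarboxylate | COC(=O)[C@H](O)[C@H](CC(=O)OC)C(=O)OCC=C | intermediate
20 | (4R,5R,9S,10S)‑15‑(tert‑butyldiphenylsilyloxy)drim‑8(12)‑en‑11‑yl trifluoromethanesulfonate | C=C1CC[C@H]2[C@](C)(CO[Si](c3ccccc3)(c3ccccc3)C(C)(C)C)CCC[C@]2(C)[C@H]1COS(=O)(=O)C(F)(F)F | intermediate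
21 | 3‑allyl 2‑tert‑butyl 1‑methyl (1R,2S)‑1‑{[(4R,5R,9S,10S)‑15‑(tert‑butyldiphenylsilyloxy)drim‑8(12)‑en‑11‑yl]oxy}propane‑1,2,3‑tricarboxylate | C=C1CC[C@H]2[C@](C)(CO[Si](c3ccccc3)(c3ccccc3)C(C)(C)C)CCC[C@]2(C)[C@H]1CO[C@@H](C(=O)OC)[C@H](CC(=O)OCC=C)C(=O)OC(C)(C)C | intermediate
22 | 2‑allyl 1,3‑dimethyl (1R,2S)‑1‑{[(4R,5R,9S,10S)‑15‑(tert‑butyldiphenylsilyloxy)drim‑8(12)‑en‑11‑yl]oxy}propane‑1,2,3‑tricarboxylate | C=C1CC[C@H]2[C@](C)(CO[Si](c3ccccc3)(c3ccccc3)C(C)(C)C)CCC[C@]2(C)[C@H]1CO[C@@H](C(=O)OC)[C@H](CC(=O)OC)C(=O)OCC=C | intermediate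
23 | 3‑allyl 1‑methyl 2‑hydrogen (1R,2S)‑1‑{[(4R,5R,9S,10S)‑15‑(tert‑butyldiphenylsilyloxy)drim‑8(12)‑en‑11‑yl]oxy}propane‑1,2,3‑tricarboxylate | C=C1CC[C@H]2[C@](C)(CO[Si](c3ccccc3)(c3ccccc3)C(C)(C)C)CCC[C@]2(C)[C@H]1CO[C@@H](C(=O)OC)[C@H](CC(=O)OCC=C)C(=O)O | intermediate
24 | 2‑allyl 1,3‑dimethyl (1R,2S)‑1‑{[(4R,5R,9S,10S)‑15‑hydroxydrim‑8(12)‑en‑11‑yl]oxy}propane‑1,2,3‑tricarboxylate | C=C1CC[C@H]2[C@](C)(CO)CCC[C@]2(C)[C@H]1CO[C@@H](C(=O)OC)[C@H](CC(=O)OC)C(=O)OCC=C | intermediate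
25 | two‑unit ester: C‑2 carboxyl of 23 esterified by the C‑15 oxygen of 24 (silyl ether on the other unit) | C=C1CC[C@H]2[C@](C)(COC(=O)[C@@H](CC(=O)OCC=C)[C@@H](OC[C@H]3C(=C)CC[C@H]4[C@](C)(CO[Si](c5ccccc5)(c5ccccc5)C(C)(C)C)CCC[C@]34C)C(=O)OC)CCC[C@]2(C)[C@H]1CO[C@@H](C(=O)OC)[C@H](CC(=O)OC)C(=O)OCC=C | intermediate
26 | two‑unit ester with free C‑15 hydroxyl | C=C1CC[C@H]2[C@](C)(COC(=O)[C@@H](CC(=O)OCC=C)[C@@H](OC[C@H]3C(=C)CC[C@H]4[C@](C)(CO)CCC[C@]34C)C(=O)OC)CCC[C@]2(C)[C@H]1CO[C@@H](C(=O)OC)[C@H](CC(=O)OC)C(=O)OCC=C | intermediate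
27 | three‑unit triallyl ester, terminal C‑15 silyl ether | C=C1CC[C@H]2[C@](C)(COC(=O)[C@@H](CC(=O)OCC=C)[C@@H](OC[C@H]3C(=C)CC[C@H]4[C@](C)(COC(=O)[C@@H](CC(=O)OCC=C)[C@@H](OC[C@H]5C(=C)CC[C@H]6[C@](C)(CO[Si](c7ccccc7)(c7ccccc7)C(C)(C)C)CCC[C@]56C)C(=O)OC)CCC[C@]34C)C(=O)OC)CCC[C@]2(C)[C@H]1CO[C@@H](C(=O)OC)[C@H](CC(=O)OC)C(=O)OCC=C | intermediate
28 | three‑unit triallyl ester, terminal C‑15 hydroxyl free | C=C1CC[C@H]2[C@](C)(COC(=O)[C@@H](CC(=O)OCC=C)[C@@H](OC[C@H]3C(=C)CC[C@H]4[C@](C)(COC(=O)[C@@H](CC(=O)OCC=C)[C@@H](OC[C@H]5C(=C)CC[C@H]6[C@](C)(CO)CCC[C@]56C)C(=O)OC)CCC[C@]34C)C(=O)OC)CCC[C@]2(C)[C@H]1CO[C@@H](C(=O)OC)[C@H](CC(=O)OC)C(=O)OCC=C | intermediate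
29 | target | C=C1CC[C@H]2[C@](C)(COC(=O)[C@@H](CC(=O)O)[C@@H](OC[C@H]3C(=C)CC[C@H]4[C@](C)(COC(=O)[C@@H](CC(=O)O)[C@@H](OC[C@H]5C(=C)CC[C@H]6[C@](C)(CO)CCC[C@]56C)C(=O)OC)CCC[C@]34C)C(=O)OC)CCC[C@]2(C)[C@H]1CO[C@@H](C(=O)OC)[C@H](CC(=O)OC)C(=O)O | target

**Totals.** 26 steps in all; the longest linear sequence is 19 steps (1 → 12 by steps 1–11, then steps 17, 18, 20, 22, 23, 24, 25, 26).

**Steps most likely to fail**

Step 18 (step 19 is the same reaction). The displacement at the β‑branched C‑11 by a hindered, weakly nucleophilic α‑hydroxy ester may be slow. The triflate may instead eliminate or ionise with participation of the homoallylic alkene, and the hydroxy triester may lactonise. The fallback reverses the polarity of the ether‑forming step. It sets out from 17. Mitsunobu inversion with chloroacetic acid (PPh3, diisopropyl azodicarboxylate, THF) should give 3‑allyl 2‑tert‑butyl 1‑methyl (1S,2S)‑1‑(chloroacetoxy)propane‑1,2,3‑tricarboxylate F1. Thiourea and NaHCO3 in ethanol remove the chloroacetyl group to give the C‑1 epimeric hydroxy triester F2. Tf2O and 2,6‑lutidine at −78 °C give the α‑triflyloxy triester F3. Alcohol 12 then displaces the triflate with inversion at C‑1 (2,6‑di‑tert‑butyl‑4‑methylpyridine, CH2Cl2, −20 °C → rt), an SN2 reaction typical of α‑sulfonyloxy esters, run cold and with a non‑nucleophilic base to hold back β‑elimination, and the route is rejoined at 21.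

Step 2. Hydride migration to the 1,2‑dione, a stepwise opening that erodes the transfer of configuration, or deformylation of the β‑keto aldehyde may compete. The fallback keeps the seven‑to‑six ring contraction but uses the rearrangement of an epoxy silyl ether. It sets out from 2. Luche reduction (NaBH4, CeCl3·7H2O, MeOH) gives the epoxy alcohol F4 and silylation (TBSOTf, 2,6‑lutidine) the epoxy silyl ether F5. MeAl(OAr)2 (Ar = 4‑bromo‑2,6‑di‑tert‑butylphenyl) in CH2Cl2 at −78 °C should then shift the silyloxy‑bearing ring carbon anti to the epoxide oxygen to give the ring‑contracted 2‑(tert‑butyldimethylsilyloxy)‑1‑methylcyclohexane‑1‑carbaldehyde F6. NaBH4 gives the silyloxy alcohol F7 and Bu4NF the diol F8. NaOCl in acetic acid oxidises the secondary alcohol in preference to the primary one and returns to the route at 4.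

Step 22 (step 24 is the same reaction). The activated acid carries an α‑hydrogen and a β‑alkoxy group, so epimerisation or β‑elimination may occur, and acylation of the neopentyl‑type C‑15 hydroxyl by a bulky acid may stall. The fallback changes the order of bond formation: ester first with a small acid, ether afterwards. It sets out from 17. Silylation (TBDPSCl, imidazole, DMAP, DMF) gives the silyl ether F9 and ZnBr2 in CH2Cl2 the acid F10. Esterification of F10 with alcohol 24 (2‑methyl‑6‑nitrobenzoic anhydride, DMAP, Et3N) gives the ester F11, and HF·pyridine the hydroxy ester F12. Ether formation of F12 with triflate 20 under the conditions of step 18 rejoins the route at 25.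

**Further compounds**
F1 | step 18 | 3‑allyl 2‑tert‑butyl 1‑methyl (1S,2S)‑1‑(chloroacetoxy)propane‑1,2,3‑tricarboxylate | COC(=O)[C@@H](OC(=O)CCl)[C@H](CC(=O)OCC=C)C(=O)OC(C)(C)C
F2 | step 18 | 3‑allyl 2‑tert‑butyl 1‑methyl (1S,2S)‑1‑hydroxypropane‑1,2,3‑tricarboxylate | COC(=O)[C@@H](O)[C@H](CC(=O)OCC=C)C(=O)OC(C)(C)C
F3 | step 18 | 3‑allyl 2‑tert‑butyl 1‑methyl (1S,2S)‑1‑(trifluoromethylsulfonyloxy)propane‑1,2,3‑tricarboxylate | COC(=O)[C@@H](OS(=O)(=O)C(F)(F)F)[C@H](CC(=O)OCC=C)C(=O)OC(C)(C)C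
F4 | step 2 | 2,3‑epoxy‑3‑methylcycloheptan‑1‑ol (epoxide configured as in 2, carbinol epimers) | OC1CCCC[C@@]2(C)O[C@@H]12
F5 | step 2 | tert‑butyldimethylsilyl ether of F4 | CC(C)(C)[Si](C)(C)OC1CCCC[C@@]2(C)O[C@@H]12
F6 | step 2 | 2‑(tert‑butyldimethylsilyloxy)‑1‑methylcyclohexane‑1‑carbaldehyde (quaternary centre as in 3, silyloxy carbon as epimers) | O=C[C@]1(C)CCCCC1O[Si](C)(C)C(C)(C)C
F7 | step 2 | [2‑(tert‑butyldimethylsilyloxy)‑1‑methylcyclohexyl]methanol (quaternary centre as in 4) | OC[C@]1(C)CCCCC1O[Si](C)(C)C(C)(C)C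
F8 | step 2 | 2‑(hydroxymethyl)‑2‑methylcyclohexan‑1‑ol (quaternary centre as in 4, carbinol epimers) | OC[C@]1(C)CCCCC1O
F9 | step 22 | 3‑allyl 2‑tert‑butyl 1‑methyl (1R,2S)‑1‑(tert‑butyldiphenylsilyloxy)propane‑1,2,3‑tricarboxylate | COC(=O)[C@H](O[Si](c1ccccc1)(c1ccccc1)C(C)(C)C)[C@H](CC(=O)OCC=C)C(=O)OC(C)(C)C
F10 | step 22 | 3‑allyl 1‑methyl 2‑hydrogen (1R,2S)‑1‑(tert‑butyldiphenylsilyloxy)propane‑1,2,3‑tricarboxylate | COC(=O)[C@H](O[Si](c1ccccc1)(c1ccccc1)C(C)(C)C)[C@H](CC(=O)OCC=C)C(=O)O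
F11 | step 22 | ester of F10 with the C‑15 oxygen of 24 | C=C1CC[C@H]2[C@](C)(COC(=O)[C@@H](CC(=O)OCC=C)[C@@H](O[Si](c3ccccc3)(c3ccccc3)C(C)(C)C)C(=O)OC)CCC[C@]2(C)[C@H]1CO[C@@H](C(=O)OC)[C@H](CC(=O)OC)C(=O)OCC=C
F12 | step 22 | desilylated hydroxy ester from F11 | C=C1CC[C@H]2[C@](C)(COC(=O)[C@@H](CC(=O)OCC=C)[C@@H](O)C(=O)OC)CCC[C@]2(C)[C@H]1CO[C@@H](C(=O)OC)[C@H](CC(=O)OC)C(=O)OCC=C
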